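Amounts first: these recipes give partner at 1.20 times the charge of starting material, and you want a quick number on your hunch that spring, with its slow feed, comes out ahead.

the same everywhere: second substrate 15.0 mM; third substrate 15.0 mM; time 30 h

| charge | starting material | partner | remark |
|---|---|---|---|
| noon | 15 mM (in portions, 4, over 25 h) | 18.0 mM | first portion at the start, last at 25 h |
| winter | 15 mM | 18.0 mM (fed, over 25 h) | all else is in the flask from the start; the feed brings no volume worth counting |
| dawn | 15 mM | 18.0 mM | everything together at the start |
| spring | 15 mM (fed, over 25 h) | 18.0 mM | all else is in the flask from the start; the feed brings no volume worth counting |

    starting material + partner → target (k1 = 1.8 M⁻¹ h⁻¹)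
    partner → decomposed reagent (k2 = 0.015 h⁻¹)
    starting material + target → side product (k3 = 0.81 M⁻¹ h⁻¹)
    second substrate + partner → second product (k4 = 2.1 M⁻¹ h⁻¹)
    third substrate + partner → third product (k5 = 0.076 M⁻¹ h⁻¹)

- which flask leads in amount of target, in percent of the starting material charged ("all alike" within 1.5 percentage points) (noon / winter / dawn / spring / all alike)
- how much target is there at the end, in percent of the starting material charged: noon
- how much target is there at the end, in percent of the starting material charged: winter
- how much target is there at the end, in percent of the starting material charged: dawn
- how much target is there at the end, in percent of the starting material charged: spring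

- a species is counted by the starting material in it: one side product counts as two
- run time (noon): 30 h

Test the hunch on dawn first. Follow one partner molecule at the start and price its exits. With the substrates at their charges, these are pseudo-first-order rates:

to target: 0.0270 h⁻¹
to second product: 0.0315 h⁻¹
to third product: 0.001140 h⁻¹
to decomposed reagent: 0.0150 h⁻¹

Take the exit to target over the sum of the exits and call it the partner share, the part of spent partner that makes target:

partner share in dawn: 36.2 %

Now multiply by the partner available and the part of it spent. At these rates partner in dawn lives 13.4 h, so by 30 h the spent part reckons to 89.3 %:

target made in dawn: 38.8 % of the charge

Treat that as my rough figure for dawn: it holds the rates at their starting values. Now turn to spring. Feeding starting material narrows the exit to target, while the other exits, together wider than it, stay open. So drop the hunch: I put dawn ahead of spring.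

The forecast names dawn, with 28.5 % there, 23.6 % in winter, 17.8 % in noon and 17.6 % in spring, on the ground that “early contact between starting material and partner decides the yield”. My rough figure for dawn stands above the forecast's figure for dawn.

The simulation gives dawn, as the forecast said: 29.0 % in dawn, 23.6 % in winter, 18.0 % in noon and 17.4 % in spring. Dawn still holds 16.9 % of its partner at 30.0 h. Now run the share on spring, where starting material averaged 42.9 % of the charge over the first 25 h. Keep the other exits as charged, and the spring share comes to 19.6 %. With 78.7 % of its partner spent, that reckons to 18.5 % of the charge made as target in spring. Spring ends at 30.0 h with target 17.4 % and side product 3.97 %.

The rate constants stand for no real mixture; no experiment stands behind them.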